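**Retrosynthetic overview**
1. The strategy rests on the C1–C11 bond of the eleven-membered carbocycle. C11 is a secondary carbinol bonded directly to C1, the ring carbon that bears the exocyclic methylene. This 2-methylene-1-ol unit is opened to a C1 alkenyl iodide and a C11 aldehyde (Nozaki–Hiyama–Kishi closure, acid masked as tert-butyl ester).
2. The open-chain iodoalkene aldehyde is cut at C4=C5 (Horner–Wadsworth–Emmons) into 4-iodopent-4-enal (C1–C4) and a C5 phosphonoacetate carrying C6–C11.
3. C5–C6 comes from alkylating tert-butyl diethylphosphonoacetate with a C6 iodide made from a C6–C7 epoxide. Hydrolytic kinetic resolution of that epoxide sets C7.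
4. C7–C11, including the C9 gem-dimethyl group, come from 3,3-dimethylglutaric anhydride, and C6 from a Wittig methylenation.
5. Ring order: there is only one ring. It is closed in step 17, and the last step frees the acid.

Key step: step 17

Numbering used throughout: C1 (bears =CH2), C2, C3, C4=C5 (C5 bears the carboxyl group; C3 and C6 cis, E by the CIP rules), C6, C7 (isovalerate, S), C8, C9 (gem-dimethyl), C10, C11 (carbinol, S).

Assumption: the sense of induction of the chromium ligand on this macrocyclic substrate cannot be derived with certainty. The route is written with the enantiomer of the ligand, from D- or L-valinol, that favours the 11S carbinol in a trial cyclisation.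

**Step 1**
Reactants: 1 3,3-dimethylglutaric anhydride
Product: 3 4,4-dimethyloxan-2-one (δ-lactone), via 5-hydroxy-3,3-dimethylpentanoic acid 2 (not isolated)
Conditions: NaBH4 (1.1 equiv), THF, 0 °C to rt; then 6 M HCl, rt
Reagents that add atoms: none
Why: Borohydride reduction of a cyclic anhydride stops at the hydroxy carboxylate, which lactonises on acidification; the anhydride is symmetrical, so no regiochemical question arises.

**Step 2**
Reactants: 3 4,4-dimethyloxan-2-one
Product: 4 4,4-dimethyloxan-2-ol (lactol)
Conditions: iBu2AlH (1.1 equiv), CH2Cl2, −78 °C; Rochelle salt work-up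
Reagents that add atoms: none
Why: Partial lactone reduction with iBu2AlH at low temperature gives a stable aluminium hemiacetal that is released as the lactol only on work-up.

**Step 3**
Reactants: 4 4,4-dimethyloxan-2-ol
Product: 5 3,3-dimethylhex-5-en-1-ol
Conditions: Ph3PCH3Br (2.5 equiv), KOtBu (2.4 equiv), THF, 0 °C to rt
Reagents that add atoms: methyltriphenylphosphonium bromide, C[P+](c1ccccc1)(c1ccccc1)c1ccccc1.[Br-]
Why: Wittig methylenation of the hydroxy aldehyde tautomer of the lactol; excess ylide covers the free hydroxyl group and adds C6 as the terminal methylene.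

**Step 4**
Reactants: 5 3,3-dimethylhex-5-en-1-ol
Product: 6 1-{[(3,3-dimethylhex-5-en-1-yl)oxy]methyl}-4-methoxybenzene (PMB ether of 5)
Conditions: NaH, 4-methoxybenzyl chloride, Bu4NI (cat.), THF–DMF, 0 °C to rt
Reagents that add atoms: 4-methoxybenzyl chloride, COc1ccc(CCl)cc1
Why: Williamson ether synthesis on an unhindered primary alkoxide; the ether keeps the C11 oxygen from opening the later epoxide in a 6-exo mode and can be removed under neutral oxidative conditions.

**Step 5**
Reactants: 6 PMB ether of 3,3-dimethylhex-5-en-1-ol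
Product: 7 rac-2-{4-[(4-methoxybenzyl)oxy]-2,2-dimethylbutyl}oxirane
Conditions: mCPBA, CH2Cl2, 0 °C to rt
Reagents that add atoms: mCPBA, O=C(OO)c1cccc(Cl)c1
Why: Prilezhaev epoxidation of the only alkene in the molecule; the product is racemic at C7.

**Step 6**
Reactants: 7 racemic epoxide
Product: 8 (S)-2-{4-[(4-methoxybenzyl)oxy]-2,2-dimethylbutyl}oxirane
Conditions: (S,S)-N,N'-bis(3,5-di-tert-butylsalicylidene)-1,2-cyclohexanediaminocobalt acetate, (S,S)-(salen)Co(OAc), 0.5 mol%; H2O (0.55 equiv), THF, 0 °C to rt
Reagents that add atoms: none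
Why: Hydrolytic kinetic resolution; the (S,S) trivalent cobalt salen complex should hydrolyse the R enantiomer of a simple alkyl oxirane much faster, so the unreacted S epoxide, which holds the C7 configuration of the target, is separated from the polar diol.

**Step 7**
Reactants: 8 (S)-epoxide
Product: 9 (2S)-1-iodo-6-[(4-methoxybenzyl)oxy]-4,4-dimethylhexan-2-ol
Conditions: LiI (1.5 equiv), AcOH (2 equiv), THF, rt
Reagents that add atoms: lithium iodide, [Li+].[I-]
Why: Acid-assisted SN2 opening of a terminal epoxide by iodide at the unsubstituted carbon C6; the C7–O bond is not touched, so C7 is retained.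

**Step 8**
Reactants: 9 (S)-iodohydrin
Product: 10 {[(2S)-1-iodo-6-[(4-methoxybenzyl)oxy]-4,4-dimethylhexan-2-yl]oxy}triethylsilane
Conditions: TESOTf, 2,6-lutidine, CH2Cl2, −78 to 0 °C
Reagents that add atoms: triethylsilyl triflate, CC[Si](CC)(CC)OS(=O)(=O)C(F)(F)F
Why: O-silylation with a silyl triflate and a hindered weak base is fast at low temperature and avoids re-closure of the iodohydrin to the epoxide.

**Step 9**
Reactants: 10 iodide with C7 triethylsilyl ether; 11 tert-butyl diethylphosphonoacetate
Product: 12 tert-butyl (4S)-2-(diethoxyphosphoryl)-8-[(4-methoxybenzyl)oxy]-6,6-dimethyl-4-(triethylsilyloxy)octanoate (both C2 epimers)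
Conditions: 11 (2 equiv), NaH (1.9 equiv), DMF, 0 °C to rt; then 10, 65 °C
Reagents that add atoms: none
Why: SN2 alkylation of a sodium phosphonoacetate with a primary iodide in a dipolar aprotic solvent forms C5–C6; the silyl ether at C7 blocks the alkoxide-triggered phosphoryl transfer and cyclopropane formation that direct epoxide opening would invite, and the new C5 centre is of no consequence because it becomes sp2.

**Step 10**
Reactants: 13 pent-4-yn-1-ol
Product: 14 4-iodopent-4-en-1-ol
Conditions: NaI, Me3SiCl, H2O (0.5 equiv), MeCN, rt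
Reagents that add atoms: sodium iodide, [Na+].[I-]
Why: Markovnikov hydroiodination of a terminal alkyne with hydrogen iodide generated in the flask gives the 2-iodoalk-1-ene.

**Step 11**
Reactants: 14 4-iodopent-4-en-1-ol
Product: 15 4-iodopent-4-enal
Conditions: Dess–Martin periodinane, CH2Cl2, 0 °C to rt; used promptly
Reagents that add atoms: none
Why: Dess–Martin oxidation stops at the aldehyde under near-neutral conditions that leave the alkenyl iodide intact.

**Step 12**
Reactants: 12 phosphonate; 15 4-iodopent-4-enal
Product: 16 tert-butyl (2E)-6-iodo-2-[(2S)-6-(4-methoxybenzyloxy)-4,4-dimethyl-2-(triethylsilyloxy)hexyl]hepta-2,6-dienoate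
Conditions: LiN(SiMe3)2 (1.05 equiv), DME, 0 °C; then 15, 0 °C to rt; chromatography
Reagents that add atoms: none
Why: Horner–Wadsworth–Emmons olefination forms C4=C5; the bulky tert-butyl ester, lithium counter-ion, DME and ambient temperature favour equilibration of the adducts towards the E enoate (ester trans to C3, C3 and C6 cis), and the minor Z isomer is removed by chromatography.

**Step 13**
Reactants: 16 triethylsilyl ether
Product: 17 tert-butyl (2E)-2-[(2S)-2-hydroxy-6-(4-methoxybenzyloxy)-4,4-dimethylhexyl]-6-iodohepta-2,6-dienoate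
Conditions: pyridinium p-toluenesulfonate (cat.), MeOH–CH2Cl2, 0 °C
Reagents that add atoms: none
Why: Mild acid-catalysed methanolysis removes the triethylsilyl ether while the PMB ether and tert-butyl ester survive, and the bulk and conjugation of that ester hold back γ-lactonisation of the free C7 hydroxyl group.

**Step 14**
Reactants: 17 C7 alcohol; 18 isovaleryl chloride
Product: 19 tert-butyl (2E)-6-iodo-2-[(2S)-6-(4-methoxybenzyloxy)-4,4-dimethyl-2-(3-methylbutanoyloxy)hexyl]hepta-2,6-dienoate
Conditions: 18 (1.5 equiv), pyridine, DMAP (cat.), CH2Cl2, 0 °C to rt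
Reagents that add atoms: none
Why: DMAP-catalysed O-acylation of a secondary alcohol with an acid chloride; the reaction takes place at oxygen, so C7 keeps its configuration.

**Step 15**
Reactants: 19 PMB ether
Product: 20 tert-butyl (2E)-2-[(2S)-6-hydroxy-4,4-dimethyl-2-(3-methylbutanoyloxy)hexyl]-6-iodohepta-2,6-dienoate
Conditions: DDQ (1.3 equiv), CH2Cl2–pH 7 phosphate buffer (10:1), 0 °C to rt
Reagents that add atoms: none
Why: Oxidative PMB cleavage; DDQ abstracts hydride from the electron-rich benzylic position and water hydrolyses the oxocarbenium ion, under neutral conditions that spare both esters, the enoate and the alkenyl iodide.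

**Step 16**
Reactants: 20 primary alcohol
Product: 21 tert-butyl (2E)-2-[(2S)-4,4-dimethyl-2-(3-methylbutanoyloxy)-6-oxohexyl]-6-iodohepta-2,6-dienoate (seco C1 iodoalkene C11 aldehyde)
Conditions: Dess–Martin periodinane, CH2Cl2, 0 °C to rt
Reagents that add atoms: none
Why: Dess–Martin oxidation of the C11 primary alcohol; the aldehyde has no α-stereocentre and the quaternary C9 rules out β-elimination.

**Step 17**
Reactants: 21 seco iodoalkene aldehyde
Product: 23 tert-butyl (1E,6S,10S)-6-hydroxy-8,8-dimethyl-5-methylidene-10-(3-methylbutanoyloxy)cycloundec-1-ene-1-carboxylate (tert-butyl ester of the target), via alkenylchromium species 22 (not isolated)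
Conditions: CrCl2 (8 equiv), N-[2-(4-isopropyl-4,5-dihydro-1,3-oxazol-2-yl)-6-methylphenyl]methanesulfonamide (8.5 equiv, the enantiomer that gives 23), Et3N (8.5 equiv), NiCl2 (1 mol% of the chromium), THF–MeCN, rt; 21 added by syringe pump over 12 h to about 2 mM; aqueous work-up
Reagents that add atoms: none
Why: CrCl2 reduces NiCl2 to zerovalent nickel, which inserts into the C1–I bond and passes the alkenyl group to trivalent chromium to give 22, and 22 adds 1,2 to the C11 aldehyde; this is the Nozaki–Hiyama–Kishi reaction in its macrocyclising form, known for 2-iodoalk-1-enes that close medium rings to exocyclic-methylene carbinols. The ring closes in an 11-exo-trig mode: C1 attacks the carbonyl carbon C11, both become ring atoms, and the oxygen and the methylene stay outside the ring. The new C11 centre is controlled by the chiral oxazoline sulfonamide bound to chromium, which shields one face of the coordinated aldehyde, because the only resident centre, C7, lies four bonds away and should exert little bias. The step needs chemoselectivity for the aldehyde over two esters and the enoate; alkenylchromium reagents are weakly basic and do not attack esters, and addition to C4=C5 would demand a 4-exo or 5-endo closure. Ring closure must outrun dimerisation, which is served by slow addition to high dilution, by the C4=C5 alkene that holds C3 and C6 cis, and by the gem-dimethyl group at C9. The nickel loading is kept low to suppress homocoupling of the alkenyl iodide to a diene.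

**Step 18**
Reactants: 23 tert-butyl ester of the target
Product: 25 (1E,6S,10S)-6-hydroxy-8,8-dimethyl-5-methylidene-10-(3-methylbutanoyloxy)cycloundec-1-ene-1-carboxylic acid (target), via bis(trimethylsilyl) derivative 24 (not isolated)
Conditions: Me3SiOTf (4 equiv), 2,6-lutidine (6 equiv), CH2Cl2, 0 °C to rt; then 10% aq. citric acid, THF–MeOH, 0 °C
Reagents that add atoms: none
Why: Silyl-triflate-mediated tert-butyl ester cleavage; silylation of the ester carbonyl releases the tert-butyl group as isobutene under lutidine buffering, the C11 hydroxyl group is silylated in passing, and both silyl groups fall off in the mild acidic work-up, so no strong protic acid that could ionise the allylic carbinol or start transannular reactions is needed.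

**Compound list**
1 | 3,3-dimethylglutaric anhydride | CC1(C)CC(=O)OC(=O)C1 | starting material
2 | 5-hydroxy-3,3-dimethylpentanoic acid (not isolated) | OCCC(C)(C)CC(=O)O | intermediate
3 | 4,4-dimethyloxan-2-one | CC1(C)CCOC(=O)C1 | intermediate
4 | 4,4-dimethyloxan-2-ol | CC1(C)CCOC(O)C1 | intermediate
5 | 3,3-dimethylhex-5-en-1-ol | C=CCC(C)(C)CCO | intermediate
6 | 1-{[(3,3-dimethylhex-5-en-1-yl)oxy]methyl}-4-methoxybenzene | C=CCC(C)(C)CCOCc1ccc(OC)cc1 | intermediate
7 | rac-2-{4-[(4-methoxybenzyl)oxy]-2,2-dimethylbutyl}oxirane | C1OC1CC(C)(C)CCOCc1ccc(OC)cc1 | intermediate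
8 | (S)-2-{4-[(4-methoxybenzyl)oxy]-2,2-dimethylbutyl}oxirane | C1[C@@H](O1)CC(C)(C)CCOCc1ccc(OC)cc1 | intermediate
9 | (2S)-1-iodo-6-[(4-methoxybenzyl)oxy]-4,4-dimethylhexan-2-ol | IC[C@@H](O)CC(C)(C)CCOCc1ccc(OC)cc1 | intermediate
10 | triethylsilyl ether of 9 | IC[C@@H](O[Si](CC)(CC)CC)CC(C)(C)CCOCc1ccc(OC)cc1 | intermediate
11 | tert-butyl diethylphosphonoacetate | CCOP(=O)(OCC)CC(=O)OC(C)(C)C | starting material
12 | tert-butyl (4S)-2-(diethoxyphosphoryl)-8-[(4-methoxybenzyl)oxy]-6,6-dimethyl-4-(triethylsilyloxy)octanoate, C2 epimers | CCOP(=O)(OCC)C(C(=O)OC(C)(C)C)C[C@@H](O[Si](CC)(CC)CC)CC(C)(C)CCOCc1ccc(OC)cc1 | intermediate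
13 | pent-4-yn-1-ol | C#CCCCO | starting material
14 | 4-iodopent-4-en-1-ol | C=C(I)CCCO | intermediate
15 | 4-iodopent-4-enal | C=C(I)CCC=O | intermediate
16 | tert-butyl (2E)-6-iodo-2-[(2S)-6-(4-methoxybenzyloxy)-4,4-dimethyl-2-(triethylsilyloxy)hexyl]hepta-2,6-dienoate | C=C(I)CC/C=C(/C(=O)OC(C)(C)C)C[C@@H](O[Si](CC)(CC)CC)CC(C)(C)CCOCc1ccc(OC)cc1 | intermediate
17 | tert-butyl (2E)-2-[(2S)-2-hydroxy-6-(4-methoxybenzyloxy)-4,4-dimethylhexyl]-6-iodohepta-2,6-dienoate | C=C(I)CC/C=C(/C(=O)OC(C)(C)C)C[C@@H](O)CC(C)(C)CCOCc1ccc(OC)cc1 | intermediate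
18 | isovaleryl chloride | CC(C)CC(Cl)=O | starting material
19 | tert-butyl (2E)-6-iodo-2-[(2S)-6-(4-methoxybenzyloxy)-4,4-dimethyl-2-(3-methylbutanoyloxy)hexyl]hepta-2,6-dienoate | C=C(I)CC/C=C(/C(=O)OC(C)(C)C)C[C@@H](OC(=O)CC(C)C)CC(C)(C)CCOCc1ccc(OC)cc1 | intermediate
20 | tert-butyl (2E)-2-[(2S)-6-hydroxy-4,4-dimethyl-2-(3-methylbutanoyloxy)hexyl]-6-iodohepta-2,6-dienoate | C=C(I)CC/C=C(/C(=O)OC(C)(C)C)C[C@@H](OC(=O)CC(C)C)CC(C)(C)CCO | intermediate
21 | tert-butyl (2E)-2-[(2S)-4,4-dimethyl-2-(3-methylbutanoyloxy)-6-oxohexyl]-6-iodohepta-2,6-dienoate | C=C(I)CC/C=C(/C(=O)OC(C)(C)C)C[C@@H](OC(=O)CC(C)C)CC(C)(C)CC=O | intermediate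
22 | C1 alkenylchromium species of trivalent chromium (not isolated; drawn as the dichloride, ligand and solvent on chromium left out) | C=C([Cr](Cl)Cl)CC/C=C(/C(=O)OC(C)(C)C)C[C@@H](OC(=O)CC(C)C)CC(C)(C)CC=O | intermediate
23 | tert-butyl (1E,6S,10S)-6-hydroxy-8,8-dimethyl-5-methylidene-10-(3-methylbutanoyloxy)cycloundec-1-ene-1-carboxylate | C=C1CC/C=C(/C(=O)OC(C)(C)C)C[C@@H](OC(=O)CC(C)C)CC(C)(C)C[C@@H]1O | intermediate
24 | trimethylsilyl ester and C11 trimethylsilyl ether of the target (not isolated) | C=C1CC/C=C(/C(=O)O[Si](C)(C)C)C[C@@H](OC(=O)CC(C)C)CC(C)(C)C[C@@H]1O[Si](C)(C)C | intermediate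
25 | (1E,6S,10S)-6-hydroxy-8,8-dimethyl-5-methylidene-10-(3-methylbutanoyloxy)cycloundec-1-ene-1-carboxylic acid | C=C1CC/C=C(/C(=O)O)C[C@@H](OC(=O)CC(C)C)CC(C)(C)C[C@@H]1O | target

**Total step count:** 18. **Longest linear sequence:** 16 (steps 1–9 and 12–18; steps 10–11 form the side branch).

**Steps most likely to fail**

1. Step 17. The conformation of the forming eleven-membered ring may override the ligand, giving poor facial selectivity at the C11 aldehyde. The bulky ligand sphere may also slow the closure.
   - The fallback sets out from 21 and comes back at 23. It separates ring closure from stereocontrol.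
   - 21 is cyclised without ligand (CrCl2, NiCl2 cat., DMSO, high dilution). The mixture of 23 and the 11R carbinol epimer F1 is accepted.
   - The mixture is oxidised with Dess–Martin periodinane to the cross-conjugated C11 ketone F2.
   - F2 is reduced by Corey–Bakshi–Shibata reduction with (R)-2-methyl-CBS-oxazaborolidine and catecholborane in toluene at −78 °C. The 2-substituted alkenyl arm at C1 is expected to act as the larger group, so hydride delivery should give the 11S alcohol 23.

2. Step 9. The SN2 displacement at the β-branched, β-silyloxy C6 iodide may be too slow. Dealkylation of the phosphonate by iodide and elimination could then take over.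
   - The fallback sets out from 8 and comes back at 12. It makes C5–C6 first and brings in phosphorus afterwards.
   - Epoxide 8 is opened at C6 with the lithium enolate of tert-butyl acetate (LiN(iPr)2, then Et3Al, THF, −78 to −40 °C). This gives tert-butyl (4R)-4-hydroxy-8-[(4-methoxybenzyl)oxy]-6,6-dimethyloctanoate F3. The spatial arrangement at C7 is unchanged; only the descriptor changes with the priorities.
   - F3 is silylated at once (TESOTf, 2,6-lutidine) to its triethylsilyl ether F4.
   - The enolate of F4 (LiN(iPr)2, THF, −78 °C) is trapped on carbon with diethyl chlorophosphite, and the phosphonite is oxidised with H2O2 on work-up to give 12.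

3. Step 12. The large α-substituent on the phosphonate may erode the E preference, or a sluggish addition may leave the base-sensitive aldehyde exposed.
   - The fallback sets out from 12 and 15 and comes back at 16. It builds the trisubstituted alkene under thermodynamic control by cross metathesis.
   - 12 is methylenated with aqueous formaldehyde and K2CO3 to tert-butyl (4S)-8-[(4-methoxybenzyl)oxy]-6,6-dimethyl-2-methylidene-4-(triethylsilyloxy)octanoate F5, a step without a geometry question.
   - 15 is converted by Wittig methylenation into 2-iodohexa-1,5-diene F6.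
   - F5 and excess F6 are joined with the second-generation Hoveyda–Grubbs catalyst, (H2IMes)Cl2Ru(=CH-o-iPrOC6H4), in refluxing CH2Cl2. The hindered 2-iodoalkene should stay out of the metathesis, and the reversible exchange should favour the E enoate 16.

**Further compounds**
F1 | step 17 | tert-butyl (1E,6R,10S)-6-hydroxy-8,8-dimethyl-5-methylidene-10-(3-methylbutanoyloxy)cycloundec-1-ene-1-carboxylate | C=C1CC/C=C(/C(=O)OC(C)(C)C)C[C@@H](OC(=O)CC(C)C)CC(C)(C)C[C@H]1O
F2 | step 17 | tert-butyl (1E,10S)-8,8-dimethyl-5-methylidene-10-(3-methylbutanoyloxy)-6-oxocycloundec-1-ene-1-carboxylate | C=C1CC/C=C(/C(=O)OC(C)(C)C)C[C@@H](OC(=O)CC(C)C)CC(C)(C)CC1=O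
F3 | step 9 | tert-butyl (4R)-4-hydroxy-8-[(4-methoxybenzyl)oxy]-6,6-dimethyloctanoate | CC(C)(C)OC(=O)CC[C@@H](O)CC(C)(C)CCOCc1ccc(OC)cc1
F4 | step 9 | tert-butyl (4R)-8-[(4-methoxybenzyl)oxy]-6,6-dimethyl-4-(triethylsilyloxy)octanoate | CC(C)(C)OC(=O)CC[C@@H](O[Si](CC)(CC)CC)CC(C)(C)CCOCc1ccc(OC)cc1
F5 | step 12 | tert-butyl (4S)-8-[(4-methoxybenzyl)oxy]-6,6-dimethyl-2-methylidene-4-(triethylsilyloxy)octanoate | C=C(C(=O)OC(C)(C)C)C[C@@H](O[Si](CC)(CC)CC)CC(C)(C)CCOCc1ccc(OC)cc1
F6 | step 12 | 2-iodohexa-1,5-diene | C=C(I)CCC=C
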